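Ring C is dissected at three bonds, O1–C8a, C4–C4a and O1–C2, so that ring A becomes an aryne spanning C4a and C8a while O1, C2, C3, C4 and ring B arrive together as one 2-aryl-3-methoxyacrylic acid. The step exploits the fact that O1 and the C4 carbonyl sit on adjacent carbons of ring A, flanked by the C5 oxygen and the quaternary C8 side chain. In a single operation the carboxyl C–O bond of the acid adds across the aryne and the freed phenoxide closes the pyranone by addition–elimination. The aryne precursor is a fully substituted ortho-silylaryl triflate bearing the 1,1-dimethylallyl group and two MOM ethers.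

Key step: step 11

Remark: atom labels (O1, C2 … C8a) follow chromen-4-one numbering of the target, with ring A the benzo ring, ring B the 2,4-dihydroxyphenyl group and ring C the pyranone; the target has no stereocentre, and the E geometry of acid 19 is erased in the ring closure, so it needs no control.

Step 1
Reactants: 1 phloroglucinol
Product: 2 3,5-bis(methoxymethoxy)phenol
Conditions: MOMCl (2.1 equiv), i-Pr2NEt, DMF, 0 °C → rt; chromatographic separation from mono- and tris-ether
Reagents that add atoms: chloromethyl methyl ether (MOMCl), COCCl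
Why: O-alkylation of the phenol with the hard electrophile MOMCl (Williamson type) with the reagent limited to two equivalents should give the bis-ether as the main component of a separable statistical mixture, of which the mono-ether can be resubmitted.

Step 2
Reactants: 2 3,5-bis(methoxymethoxy)phenol; 3 1-bromo-3-methylbut-2-ene
Product: 4 1,3-bis(methoxymethoxy)-5-[(3-methylbut-2-en-1-yl)oxy]benzene
Conditions: K2CO3, acetone, reflux
Reagents that add atoms: none
Why: Williamson ether synthesis, in which the potassium phenoxide displaces the primary allylic bromide by SN2 under polar aprotic conditions that favour O- over C-prenylation.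

Step 3
Reactants: 4 1,3-bis(methoxymethoxy)-5-[(3-methylbut-2-en-1-yl)oxy]benzene
Product: 6 3,5-bis(methoxymethoxy)-2-(2-methylbut-3-en-2-yl)phenol, via cyclohexadienone 5 (not isolated)
Conditions: PhNEt2, 190 °C, sealed tube, argon, short reaction time
Reagents that add atoms: none
Why: Aromatic Claisen rearrangement, a [3,3]-sigmatropic shift that joins the tertiary carbon of the prenyl unit to one of the two equivalent ortho carbons, after which dienone 5 tautomerises to the phenol while the amine solvent keeps the medium basic and suppresses acid-promoted ring closure.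

Step 4
Reactants: 6 3,5-bis(methoxymethoxy)-2-(2-methylbut-3-en-2-yl)phenol
Product: 7 3,5-bis(methoxymethoxy)-2-(2-methylbut-3-en-2-yl)phenyl N-(propan-2-yl)carbamate
Conditions: i-PrNCO, Et3N (cat.), CH2Cl2, rt → 40 °C
Reagents that add atoms: isopropyl isocyanate, CC(C)N=C=O
Why: Base-catalysed addition of the phenol to the isocyanate gives an N-monoalkyl carbamate, chosen because it is a strong metalation director and can later be removed by elimination instead of by attack at a carbonyl that will then be flanked on both sides.

Step 5
Reactants: 7 3,5-bis(methoxymethoxy)-2-(2-methylbut-3-en-2-yl)phenyl N-(propan-2-yl)carbamate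
Product: 11 3,5-bis(methoxymethoxy)-2-(2-methylbut-3-en-2-yl)-6-(trimethylsilyl)phenyl N-(propan-2-yl)carbamate, via N-silyl carbamate 8 (not isolated), via aryllithium 9 (not isolated), via bis-silyl carbamate 10 (not isolated)
Conditions: TMSOTf, TMEDA, Et2O, 0 °C → rt; then n-BuLi, TMEDA, −78 °C; then TMSCl, −78 °C → rt; sat. aq NH4Cl
Reagents that add atoms: chlorotrimethylsilane, C[Si](C)(C)Cl
Why: Directed ortho-metalation, in which the transiently N-silylated carbamate (the strongest director on the ring) and the C5 MOM ether together steer n-BuLi/TMEDA to the position between them (the future C4a), the aryllithium is trapped by TMSCl and the N–Si bond is hydrolysed on work-up.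

Step 6
Reactants: 11 3,5-bis(methoxymethoxy)-2-(2-methylbut-3-en-2-yl)-6-(trimethylsilyl)phenyl N-(propan-2-yl)carbamate
Product: 13 3,5-bis(methoxymethoxy)-2-(2-methylbut-3-en-2-yl)-6-(trimethylsilyl)phenyl trifluoromethanesulfonate, via silylphenol 12 (not isolated)
Conditions: DBU, Et2NH, MeCN, 40 °C; then PhNTf2, 40 °C
Reagents that add atoms: N-phenylbis(trifluoromethanesulfonimide), O=S(=O)(N(c1ccccc1)S(=O)(=O)C(F)(F)F)C(F)(F)F
Why: E1cB cleavage of the N–H carbamate (DBU deprotonates nitrogen, isopropyl isocyanate departs and is scavenged by Et2NH) frees the hindered phenoxide without nucleophilic attack at the carbonyl, and O-sulfonylation by PhNTf2 in the same flask gives the ortho-silylaryl triflate.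

Step 7
Reactants: 14 2,4-dihydroxyphenylacetic acid
Product: 15 methyl 2-(2,4-dihydroxyphenyl)acetate
Conditions: MeOH, H2SO4 (cat.), reflux
Reagents that add atoms: methanol, CO
Why: Fischer esterification in excess methanol, under which any benzofuranone formed from the 2-hydroxyl is reopened to the methyl ester.

Step 8
Reactants: 15 methyl 2-(2,4-dihydroxyphenyl)acetate
Product: 16 methyl 2-[2,4-bis(methoxymethoxy)phenyl]acetate
Conditions: MOMCl, i-Pr2NEt, CH2Cl2, 0 °C → rt
Reagents that add atoms: chloromethyl methyl ether (MOMCl), COCCl
Why: O-alkylation of both phenols with MOMCl under a hindered amine base, which is mild enough to leave the ester and its acidic methylene untouched.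

Step 9
Reactants: 16 methyl 2-[2,4-bis(methoxymethoxy)phenyl]acetate
Product: 18 methyl (E)-2-[2,4-bis(methoxymethoxy)phenyl]-3-methoxyprop-2-enoate, via sodium enolate 17 (not isolated)
Conditions: NaH, HCO2Me, THF, 0 °C → rt; then Me2SO4, DMF (co-solvent), rt
Reagents that add atoms: methyl formate, COC=O; dimethyl sulfate, COS(=O)(=O)OC
Why: Crossed Claisen condensation of the ester enolate with methyl formate gives the stabilised enolate 17, and O-methylation by the hard electrophile Me2SO4 should give the β-methoxyacrylate as the E isomer (methoxy anti to the ester), the usual outcome of this sequence.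

Step 10
Reactants: 18 methyl (E)-2-[2,4-bis(methoxymethoxy)phenyl]-3-methoxyprop-2-enoate
Product: 19 (E)-2-[2,4-bis(methoxymethoxy)phenyl]-3-methoxyprop-2-enoic acid
Conditions: LiOH·H2O, THF/MeOH/H2O, rt; then dilute HCl to pH 4–5, 0 °C
Reagents that add atoms: lithium hydroxide, [Li+].[OH-]
Why: Saponification of the methyl ester by acyl–oxygen cleavage, after which the carboxylate protects the enol ether from conjugate attack by hydroxide, and careful cold acidification to pH 4–5 should spare the MOM ethers and the enol ether.

Step 11
Reactants: 13 3,5-bis(methoxymethoxy)-2-(2-methylbut-3-en-2-yl)-6-(trimethylsilyl)phenyl trifluoromethanesulfonate; 19 (E)-2-[2,4-bis(methoxymethoxy)phenyl]-3-methoxyprop-2-enoic acid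
Product: 22 3-[2,4-bis(methoxymethoxy)phenyl]-5,7-bis(methoxymethoxy)-8-(2-methylbut-3-en-2-yl)chromen-4-one, via aryne 20 (not isolated), via caesium phenoxide 21 (not isolated)
Conditions: CsF (4 equiv, dried), 13 (1.3 equiv), THF, sealed tube, 125 °C
Reagents that add atoms: none
Why: Proposed new method: desilylation of 13 by fluoride with loss of triflate unmasks aryne 20, which is attacked at C8a by a carboxylate oxygen of the caesium salt of 19, and the negative charge appearing at C4a is captured by the new ester carbonyl through a four-membered transition structure, so that the acyl group ends on C4a and the oxygen stays on C8a as phenoxide 21. The closest known reaction type is the insertion of arynes into the carboxyl C–O bond of carboxylic acids to give ortho-hydroxyaryl ketones, which with α,β-unsaturated acids continues by oxa-Michael addition to 4-chromanones; new here are the β-methoxy leaving group, which should turn that conjugate addition into an addition–elimination delivering the chromone directly, and the fully substituted aryne. Ring C closes by 6-endo-trig attack of the C8a phenoxide on C2 and loss of methoxide from the resulting enolate, a closure familiar from isoflavone syntheses through 2-hydroxyaryl β-alkoxyvinyl or β-aminovinyl ketones. No stereocentre is formed, and the alkene geometry of 19 is lost at the enolate stage. The step needs attack of the carboxylate at C8a and not at C4a: the inductively withdrawing MOM-oxy group on C5 distorts the aryne toward attack at the remote carbon and stabilises charge at C4a, which for a small oxygen nucleophile should outweigh the steric screening of C8a by the adjacent tert-alkyl group. Hot THF with excess CsF is chosen so that the acyl shift outruns protonation of the C4a carbanion, and the cascade itself consumes no proton.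

Step 12
Reactants: 22 3-[2,4-bis(methoxymethoxy)phenyl]-5,7-bis(methoxymethoxy)-8-(2-methylbut-3-en-2-yl)chromen-4-one
Product: 23 3-(2,4-dihydroxyphenyl)-5,7-dihydroxy-8-(2-methylbut-3-en-2-yl)chromen-4-one
Conditions: conc. aq HCl (few equiv), MeOH, 45 °C
Reagents that add atoms: none
Why: Acid-catalysed acetal exchange with methanol cleaves all four aryl MOM ethers as dimethoxymethane, while the monosubstituted vinyl group, which could ionise only to a secondary cation, should resist hydration and ring closure onto the C7 hydroxyl under these mild conditions.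

Compound list
1 | phloroglucinol (benzene-1,3,5-triol) | Oc1cc(O)cc(O)c1 | starting material
2 | 3,5-bis(methoxymethoxy)phenol | COCOc1cc(O)cc(OCOC)c1 | intermediate
3 | 1-bromo-3-methylbut-2-ene (prenyl bromide) | CC(C)=CCBr | starting material
4 | 1,3-bis(methoxymethoxy)-5-[(3-methylbut-2-en-1-yl)oxy]benzene | COCOc1cc(OCC=C(C)C)cc(OCOC)c1 | intermediate
5 | 3,5-bis(methoxymethoxy)-6-(2-methylbut-3-en-2-yl)cyclohexa-2,4-dien-1-one (racemic, transient) | O=C1C=C(OCOC)C=C(OCOC)C1C(C)(C)C=C | intermediate (not isolated)
6 | 3,5-bis(methoxymethoxy)-2-(2-methylbut-3-en-2-yl)phenol | C=CC(C)(C)c1c(O)cc(OCOC)cc1OCOC | intermediate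
7 | 3,5-bis(methoxymethoxy)-2-(2-methylbut-3-en-2-yl)phenyl N-(propan-2-yl)carbamate | C=CC(C)(C)c1c(OC(=O)NC(C)C)cc(OCOC)cc1OCOC | intermediate
8 | 3,5-bis(methoxymethoxy)-2-(2-methylbut-3-en-2-yl)phenyl N-(propan-2-yl)-N-(trimethylsilyl)carbamate | C=CC(C)(C)c1c(OC(=O)N(C(C)C)[Si](C)(C)C)cc(OCOC)cc1OCOC | intermediate (not isolated)
9 | [4,6-bis(methoxymethoxy)-3-(2-methylbut-3-en-2-yl)-2-{[N-(propan-2-yl)-N-(trimethylsilyl)carbamoyl]oxy}phenyl]lithium | C=CC(C)(C)c1c(OC(=O)N(C(C)C)[Si](C)(C)C)c([Li])c(OCOC)cc1OCOC | intermediate (not isolated)
10 | 3,5-bis(methoxymethoxy)-2-(2-methylbut-3-en-2-yl)-6-(trimethylsilyl)phenyl N-(propan-2-yl)-N-(trimethylsilyl)carbamate | C=CC(C)(C)c1c(OC(=O)N(C(C)C)[Si](C)(C)C)c([Si](C)(C)C)c(OCOC)cc1OCOC | intermediate (not isolated)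
11 | 3,5-bis(methoxymethoxy)-2-(2-methylbut-3-en-2-yl)-6-(trimethylsilyl)phenyl N-(propan-2-yl)carbamate | C=CC(C)(C)c1c(OC(=O)NC(C)C)c([Si](C)(C)C)c(OCOC)cc1OCOC | intermediate
12 | 3,5-bis(methoxymethoxy)-2-(2-methylbut-3-en-2-yl)-6-(trimethylsilyl)phenol (present as its amidinium phenoxide) | C=CC(C)(C)c1c(O)c([Si](C)(C)C)c(OCOC)cc1OCOC | intermediate (not isolated)
13 | 3,5-bis(methoxymethoxy)-2-(2-methylbut-3-en-2-yl)-6-(trimethylsilyl)phenyl trifluoromethanesulfonate | C=CC(C)(C)c1c(OCOC)cc(OCOC)c([Si](C)(C)C)c1OS(=O)(=O)C(F)(F)F | intermediate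
14 | 2,4-dihydroxyphenylacetic acid | O=C(O)Cc1ccc(O)cc1O | starting material
15 | methyl 2-(2,4-dihydroxyphenyl)acetate | COC(=O)Cc1ccc(O)cc1O | intermediate
16 | methyl 2-[2,4-bis(methoxymethoxy)phenyl]acetate | COC(=O)Cc1ccc(OCOC)cc1OCOC | intermediate
17 | sodium 2-[2,4-bis(methoxymethoxy)phenyl]-3-methoxy-3-oxoprop-1-en-1-olate (enolate geometry not fixed) | [Na+].[O-]C=C(C(=O)OC)c1ccc(OCOC)cc1OCOC | intermediate (not isolated)
18 | methyl (E)-2-[2,4-bis(methoxymethoxy)phenyl]-3-methoxyprop-2-enoate | CO/C=C(/C(=O)OC)c1ccc(OCOC)cc1OCOC | intermediate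
19 | (E)-2-[2,4-bis(methoxymethoxy)phenyl]-3-methoxyprop-2-enoic acid | CO/C=C(/C(=O)O)c1ccc(OCOC)cc1OCOC | intermediate
20 | 1,2-didehydro-3,5-bis(methoxymethoxy)-6-(2-methylbut-3-en-2-yl)benzene (aryne across C8a and C4a) | C=CC(C)(C)C1=C(OCOC)C=C(OCOC)C#C1 | intermediate (not isolated)
21 | caesium 2-{(E)-2-[2,4-bis(methoxymethoxy)phenyl]-3-methoxyprop-2-enoyl}-3,5-bis(methoxymethoxy)-6-(2-methylbut-3-en-2-yl)phenolate | [Cs+].[O-]c1c(C(C)(C)C=C)c(OCOC)cc(OCOC)c1C(=O)/C(=C/OC)c1ccc(OCOC)cc1OCOC | intermediate (not isolated)
22 | 3-[2,4-bis(methoxymethoxy)phenyl]-5,7-bis(methoxymethoxy)-8-(2-methylbut-3-en-2-yl)chromen-4-one | C=CC(C)(C)c1c(OCOC)cc(OCOC)c2c(=O)c(-c3ccc(OCOC)cc3OCOC)coc12 | intermediate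
23 | 3-(2,4-dihydroxyphenyl)-5,7-dihydroxy-8-(2-methylbut-3-en-2-yl)chromen-4-one | C=CC(C)(C)c1c(O)cc(O)c2c(=O)c(-c3ccc(O)cc3O)coc12 | target

Total step count: 12 (steps 1–6 aryne precursor, steps 7–10 acid, step 11 union, step 12 deprotection).
Longest linear sequence: 8 steps (steps 1–6, 11 and 12).

Steps most likely to fail

Step 11 (Proposed new method). The carboxylate may add to C4a if the tert-alkyl group on C8 blocks C8a more strongly than the C5 oxygen directs, or the C4a carbanion may be protonated before the acyl shift so that the sequence stops at O-arylation. The fallback uses known chemistry, sets out from carbamate 7 and acid 19 and comes back to the route at 22. Acid 19 would be coupled with N,O-dimethylhydroxylamine hydrochloride (EDC·HCl, HOBt, i-Pr2NEt, CH2Cl2) to give the Weinreb amide (E)-2-[2,4-bis(methoxymethoxy)phenyl]-N,3-dimethoxy-N-methylprop-2-enamide F1. Carbamate 7 would be N-silylated and ortho-lithiated exactly as in step 5 to aryllithium 9, which would be quenched at −78 °C with F1 instead of TMSCl (Weinreb ketone synthesis; the amide has no acidic α-hydrogen). Aqueous work-up would give the ketone 2-{(E)-2-[2,4-bis(methoxymethoxy)phenyl]-3-methoxyprop-2-enoyl}-3,5-bis(methoxymethoxy)-6-(2-methylbut-3-en-2-yl)phenyl N-(propan-2-yl)carbamate F2. Treatment of F2 with DBU and Et2NH in MeCN at 40 °C would remove the carbamate by E1cB elimination, and the phenoxide so released would close ring C by addition–elimination with loss of methanol to give 22. Here the position of the acyl group is fixed by the directed metalation and no longer by the aryne.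

Step 3. The allyl unit may migrate on from the ortho to the para position (Cope shift of the dienone), and once the phenol is free it may isomerise by the abnormal Claisen pathway or close onto the vinyl group at the temperature required. The fallback sets out from 4 and comes back at 6. The rearrangement would be run in PhNEt2 at 190 °C in the presence of butanoic anhydride, so that the phenol is acylated as soon as it forms and the hydroxyl-dependent secondary reactions are shut off, giving 3,5-bis(methoxymethoxy)-2-(2-methylbut-3-en-2-yl)phenyl butanoate F3. Methanolysis (K2CO3, MeOH, rt) would then return phenol 6.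

Step 5. Metalation may lose site selectivity and occur between the two MOM ethers (the future C6) instead of next to the carbamate (the future C4a). The fallback sets out from 6, bypasses steps 4 and 5, and comes back at 12. Phenol 6 would be brominated ortho to the hydroxyl (NBS, i-Pr2NH cat., CH2Cl2, −78 °C; amine-mediated ortho-bromination of phenols, the alternative position being the more hindered one between two MOM ethers) to give 2-bromo-3,5-bis(methoxymethoxy)-6-(2-methylbut-3-en-2-yl)phenol F4. O-Silylation with hexamethyldisilazane would give [2-bromo-3,5-bis(methoxymethoxy)-6-(2-methylbut-3-en-2-yl)phenoxy]trimethylsilane F5. Bromine–lithium exchange (n-BuLi, THF, −78 °C) followed by 1,3 O→C silyl migration (retro-Brook rearrangement) and aqueous NH4Cl work-up would deliver silylphenol 12, which would be triflated with DBU and PhNTf2 as in the second half of step 6.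

Further compounds
F1 | step 11 | (E)-2-[2,4-bis(methoxymethoxy)phenyl]-N,3-dimethoxy-N-methylprop-2-enamide | CO/C=C(/C(=O)N(C)OC)c1ccc(OCOC)cc1OCOC
F2 | step 11 | 2-{(E)-2-[2,4-bis(methoxymethoxy)phenyl]-3-methoxyprop-2-enoyl}-3,5-bis(methoxymethoxy)-6-(2-methylbut-3-en-2-yl)phenyl N-(propan-2-yl)carbamate | C=CC(C)(C)c1c(OC(=O)NC(C)C)c(C(=O)/C(=C/OC)c2ccc(OCOC)cc2OCOC)c(OCOC)cc1OCOC
F3 | step 3 | 3,5-bis(methoxymethoxy)-2-(2-methylbut-3-en-2-yl)phenyl butanoate | C=CC(C)(C)c1c(OC(=O)CCC)cc(OCOC)cc1OCOC
F4 | step 5 | 2-bromo-3,5-bis(methoxymethoxy)-6-(2-methylbut-3-en-2-yl)phenol | C=CC(C)(C)c1c(O)c(Br)c(OCOC)cc1OCOC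
F5 | step 5 | [2-bromo-3,5-bis(methoxymethoxy)-6-(2-methylbut-3-en-2-yl)phenoxy]trimethylsilane | C=CC(C)(C)c1c(O[Si](C)(C)C)c(Br)c(OCOC)cc1OCOC
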